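At the reading at 6.0 h, the choice for the next charge is how much partner to put in, and at what dilution.

| flask | substrate | partner | remark | time |
|---|---|---|---|---|
| cedar | 0.10 M | 0.93 equiv | run made earlier |  |
| birch | 0.10 M | 2 equiv | run made earlier |  |
| elm | 0.10 M | 3.9 equiv | run made earlier |  |
| ash | 0.067 M | 1 equiv | run made earlier |  |
| amber | 0.10 M | 1.00 equiv |  | 6.0 h |
| ochre | 0.10 M | 4.00 equiv |  | 6.0 h |
| green | 0.030 M | 4.00 equiv |  | 6.0 h |
| grey | 0.030 M | 1.00 equiv |  | 6.0 h |

| run | time / h | target / % |
|---|---|---|
| cedar | 0.500 | 6.2 |
| cedar | 0.833 | 12.0 |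
| cedar | 1.50 | 23.3 |
| cedar | 3.00 | 42.3 |
| cedar | 6.00 | 57.3 |
| birch | 1.33 | 28.2 |
| birch | 2.50 | 44.0 |
| birch | 4.00 | 48.0 |
| birch | 5.00 | 46.3 |
| birch | 6.00 | 43.7 |
| elm | 0.500 | 10.2 |
| elm | 1.50 | 29.8 |
| elm | 3.00 | 29.4 |
| elm | 4.00 | 23.0 |
| elm | 6.00 | 11.8 |
| ash | 0.500 | 5.2 |
| ash | 1.50 | 21.1 |
| ash | 3.00 | 40.2 |
| ash | 4.00 | 47.5 |
| ash | 6.00 | 56.1 |

(readings scatter by 0.5 percentage points)

1. the flasks by amount of target, in percent of the substrate charged, highest first, at 6.0 h (amber / ochre / green / grey)
2. the amount of target, in percent of the substrate charged of the flask you put first, at 6.0 h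
3. the amount of target, in percent of the substrate charged of the flask you put last, at 6.0 h

- the numbers in the tables scatter by 0.5 percentage points (one standard deviation)

Elm, with partner in excess, reads 29.8% of target at 1.50 h but 11.8% at 6.00 h. Follow one molecule of target: take its loss as pseudo-first-order at a fixed surplus of partner, where the surplus is partner charged minus substrate charged, in molar. Its chance of lasting to 6.0 h then falls exponentially with the surplus. Elm has a surplus of 0.290 M, and if its substrate has passed through target by 6.00 h, the reading is the surviving share. Elm's reading then gives 7.37 L mol⁻¹ for the loss number, the logarithm of the inverse surviving share per molar of surplus at that time. Birch, with a surplus of 0.100 M, gets an estimate of 47.9%, and it reads less, 43.7%.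

Ochre, with a surplus of 0.300 M, then gets an estimate of 11.0%. Green, with 0.0900 M, gets an estimate of 51.5%. Amber and grey have no surplus by this definition, so the rule gives no usable figure for them, and cedar and ash, reading 57.3% and 56.1%, are their guides. This reckoning puts amber first and ochre last, leaves green and grey unranked, and keeps the next charge at one equivalent.

The forecast gives amber > green > grey > ochre, with 59% and 11%, and says of the middle pair: “Green and grey are close, so their order is uncertain”.

The flasks give amber > grey > green > ochre, with amber at 58.7% and ochre at 11.3%, against the 11.0% from the loss number; grey, at 46.1%, stands above green, at 41.8%, the reverse of the forecast's pair.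

    substrate + partner ⇌ intermediate A (K = 8.50 L mol⁻¹, k = 0.0520 L mol⁻¹ s⁻¹)
    substrate ⇌ intermediate B (K = 1.10, k = 2.90 × 10⁻⁴ s⁻¹)
    substrate + partner → intermediate C (k = 0.00520 L mol⁻¹ s⁻¹)
    intermediate C → target (k = 2.30 × 10⁻⁴ s⁻¹)
    partner + target → over-reaction product (k = 7.20 × 10⁻⁴ L mol⁻¹ s⁻¹)

A neighbour of amber charged with 2.50 equiv of partner has a surplus of 0.150 M, so the loss number gives an estimate of 33.1%, and that flask holds 31.8%. Amber at 6.00 h holds 58.7% of target against 13.0% of over-reaction product, with 9.9% of its partner left. There, in amber, target is still made 2.44 times faster than it is used up, each step taken net.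

All runs were generated by integration for an exercise; noise was put on by code.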